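The readings were computed with made-up constants, and the scatter is random.

The easy step comes first: in Tuesday's run D stands at 31% after 0.667 min and near 50% after 2.50 min.

- Tuesday's: Q 10 mM; L 10 mM (in portions, 4); run made earlier; portions every 50 s
- flask: Q 10 mM; L 20.0 mM (in portions, 4); time 30 min; the portions of L follow each other after 50 s, the first at the start

- Tuesday's (time / min: Z / %, D / %): 0.667: 3, 31; 1.33: 5, 44; 2.00: 9, 46; 2.50: 10, 50; 3.00: 6, 47

(scatter of a reading: 1.5 percentage points)

- in percentages every species weighs as the Q in it: one J counts as two
- what was read earlier has a scatter of 1.5 percentage points, one standard deviation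
- a reading or a percentage of Z counts all its forms, free or not

- amount of Z at 30 min, in percent of the Q charged
- amount of D at 30 min, in percent of the Q charged
- amount of J at 30 min, in percent of the Q charged

I read that rise as a first-order approach to D's plateau, which gives Q on Tuesday a lifetime τ:

τ = t / ln(plateau / (plateau − D)) = 0.689 min

This is the lowest rung of my ladder, shorter than the 0.83 min between portions. The next rung is Tuesday's last portion, at 2.50 min, when my estimate leaves 2.66% of the Q. The top rung is the new flask's 30 min, far longer than that, so I expect its end state to be written in the first minutes.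

What counts then is the split. I take Z to need L and D not to, so Z per D should grow with the L charged. From Tuesday's last three readings:

mean Z = 8.33%, mean D = 47.7%

σ = Z / (D · charge of L) = 0.0175 mM⁻¹

I carry σ, a reading with the scatter of Tuesday's run in it: the Z made per D made per mM of L charged on this schedule, a selectivity factor. I book Tuesday's remainder as J, so J per D is 0.923, and I hold that ratio. For the new flask:

Z per D = σ · 20.0 mM = 0.350

With Z, D and J summing to the Q charged, I reckon D 44.0%, Z 15.4% and J 40.6%.

The forecast differs from my reckoning: it gives Z 3%, D 50% and J 45%, with “Q should be fully consumed and Z driven low”. My Z is higher.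

The flask gives Z 13.8%, D 44.6% and J 41.6%.

    Q + L → Z (k = 0.984 M⁻¹ s⁻¹)
    Q → D (k = 0.0176 s⁻¹)
    2 Q → J (k = 1.90 M⁻¹ s⁻¹)
    L + Z ⇌ E, settled at all times (K = 47.5 M⁻¹)

In the new flask Z per D comes to 0.309 against my 0.350, and Z, with E counted in, stands at 13.8% after 30.0 min and 13.8% after 300 min. The bit-by-bit addition of L and the loss of Q to D, acting together, are each a part of what holds Z down: Z is 13.8% here, 33.6% with L charged at once and 30.7% without that loss. The neighbouring flask with 17 mM of Q has the same L, so σ again says 0.350; it gives Z 10.5% and D 36.2%, a Z per D of 0.290, while its J reaches 53.2%.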